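**Plan**

- Numbering of the target: ring O1, C2 (aryl), C3, C4 (C=O), C5, C6, side chain C7 (carbinol) and C8. The retrosynthesis cuts, in this order: the two phenolic O–benzyl bonds; the C4 carbonyl (back to a C3=C4 alkene); C7–H and C7–C8 (ketone, then Weinreb amide plus a benzylic Grignard reagent); C5–C6; the lactone C–O and ether O–CH2 bonds of a 1,4-dioxan-2-one; the bond between the two carbinol carbons.
- Enabling feature: C7 (as a carboxyl), C6, C5 and a C3=C4 alkene make up a γ,δ-unsaturated acid, and O1 on C6 leads back to the allylic, aryl-bearing C2. The oxane is therefore the [3,3] product of a 5-aryl-6-vinyl-1,4-dioxan-2-one whose lactone α-carbon becomes C6.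
- Forward order: aldehyde plus alkoxyallyl unit, glycolate ether, dioxanone, then the rearrangement, which forms the only ring of the target. After that come the C7–C8 side chain, the C4 ketone and the free phenols.
- Stereochemistry: C2 comes from reagent-controlled (Z)-γ-alkoxyallylboration; C6 by chirality transfer from the vinyl-bearing centre in the rearrangement; C7 by chelation-controlled hydride delivery.

Key step: step 5

Remark: the target is read as 2S,6R,7S with the ring substituents cis; since 4-alkoxybenzylic ethers ionise easily, no step uses a Brønsted acid stronger than a pH 4 buffer.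

**Route**

Step 1
Reactants: 1 O-benzylvanillin; 2 3-(methoxymethoxy)prop-1-ene
Product: 5 (1R,2R)-1-[4-(benzyloxy)-3-methoxyphenyl]-2-(methoxymethoxy)but-3-en-1-ol, via allylborane 3 (not isolated), via borinate 4 (not isolated)
Conditions: 2, s-BuLi, THF, −78 °C; (−)-Ipc2BOMe [(−)-B-methoxydiisopinocampheylborane, from (+)-α-pinene]; BF3·OEt2; 1, −78 °C → rt; NaOH, H2O2, 0 °C → rt
Reagents that add atoms: none
Why: Brown (Z)-γ-alkoxyallylboration, in which the Z-configured allylborane 3 adds through a closed chair transition state so that the two oxygens end syn, while the isopinocampheyl groups of the (+)-α-pinene series direct the allyl unit to the Si face of the aldehyde and so set both new centres as R.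

Step 2
Reactants: 5 (1R,2R)-1-[4-(benzyloxy)-3-methoxyphenyl]-2-(methoxymethoxy)but-3-en-1-ol; 6 bromoacetic acid
Product: 7 2-{[(1R,2R)-1-[4-(benzyloxy)-3-methoxyphenyl]-2-(methoxymethoxy)but-3-en-1-yl]oxy}acetic acid
Conditions: NaH (3 equiv), THF, 0 → 45 °C; NaH2PO4 buffer (pH 4) work-up
Reagents that add atoms: none
Why: Williamson etherification, in which the sodium alkoxide of 5 displaces bromide from sodium bromoacetate (the carboxylate protects the carbonyl from acyl attack) and no stereocentre is touched under the basic conditions.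

Step 3
Reactants: 7 2-{[(1R,2R)-1-[4-(benzyloxy)-3-methoxyphenyl]-2-(methoxymethoxy)but-3-en-1-yl]oxy}acetic acid
Product: 9 2-{[(1R,2R)-1-[4-(benzyloxy)-3-methoxyphenyl]-2-hydroxybut-3-en-1-yl]oxy}acetic acid, via bipyridinium salt 8 (not isolated)
Conditions: TMSOTf, 2,2'-bipyridyl, CH2Cl2, 0 °C → rt; then H2O, rt
Reagents that add atoms: none
Why: Silyl triflate/2,2'-bipyridyl cleavage of a methoxymethyl ether, in which the base-buffered silyl triflate activates only the acetal, water hydrolyses the bipyridinium salt 8, and the non-protic medium should spare the ionisable 4-alkoxybenzylic ether that a Brønsted acid would cleave.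

Step 4
Reactants: 9 2-{[(1R,2R)-1-[4-(benzyloxy)-3-methoxyphenyl]-2-hydroxybut-3-en-1-yl]oxy}acetic acid
Product: 10 (5R,6R)-5-[4-(benzyloxy)-3-methoxyphenyl]-6-ethenyl-1,4-dioxan-2-one
Conditions: EDCI·HCl, DMAP, CH2Cl2 (0.02 M), 0 °C → rt
Reagents that add atoms: none
Why: Steglich lactonisation, in which carbodiimide activation and DMAP-mediated acyl transfer to the allylic hydroxyl close the six-membered lactone at high dilution without touching either stereocentre, the syn diol relationship becoming the trans 5,6-substitution.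

Step 5
Reactants: 10 (5R,6R)-5-[4-(benzyloxy)-3-methoxyphenyl]-6-ethenyl-1,4-dioxan-2-one
Product: 13 (2R,6S)-6-[4-(benzyloxy)-3-methoxyphenyl]-3,6-dihydro-2H-pyran-2-carboxylic acid, via silyl ketene acetal 11 (not isolated), via trimethylsilyl ester 12 (not isolated)
Conditions: LDA, TMSCl/Et3N, THF, −100 °C → rt; PhMe, 80 °C; aq. NaHCO3, then NaH2PO4 to pH 4
Reagents that add atoms: none
Why: LDA removes a C3 proton of the lactone in the presence of TMSCl so that the ring-held silyl ketene acetal 11 forms at once, and on warming it undergoes a concerted suprafacial [3,3]-sigmatropic shift in which C3 bonds to the vinyl terminus while the allylic C6–O1 bond breaks, leaving silyl ester 12 that water hydrolyses to 13. The closest known reaction type is the Ireland–Claisen rearrangement of 6-alkenyl-1,4-dioxan-2-ones to 6-substituted 3,6-dihydro-2H-pyran-2-carboxylic acids. The dihydropyran ring (O4, C5, C6, the two vinyl carbons and C3 of 10) is closed by this pericyclic C–C bond formation through a boat-shaped, bicyclo[2.2.2]-like six-atom array, the only geometry in which the axial vinyl group reaches the ketene acetal carbon, and the ring alkene is therefore cis. The new stereocentre (C6 of the target) is controlled by the vinyl-bearing centre of 10: the vinyl group can bond only on its own ring face, and because the aryl group is trans to it the carboxyl ends cis to the aryl group, that is (2R,6S), while the aryl-bearing centre takes no part and keeps its configuration. The step needs O-silylation to outrun ring opening of the lactone enolate to a ketene, which the internal TMSCl/Et3N quench at −100 °C should secure, and it needs the trans-diaxial conformer, which the flat ester unit and the two ring oxygens make accessible.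

Step 6
Reactants: 13 (2R,6S)-6-[4-(benzyloxy)-3-methoxyphenyl]-3,6-dihydro-2H-pyran-2-carboxylic acid
Product: 14 (2R,6S)-6-[4-(benzyloxy)-3-methoxyphenyl]-N-methoxy-N-methyl-3,6-dihydro-2H-pyran-2-carboxamide
Conditions: MeNHOMe·HCl, EDCI·HCl, HOBt, N-methylmorpholine, CH2Cl2, 0 °C → rt
Reagents that add atoms: N,O-dimethylhydroxylamine hydrochloride, CNOC.Cl
Why: Carbodiimide/HOBt amide coupling to the Weinreb amide, which is neutral enough for the allylic benzylic ether and leaves the α-alkoxy centre intact because an α-alkoxy acid has no azlactone pathway.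

Step 7
Reactants: 14 (2R,6S)-6-[4-(benzyloxy)-3-methoxyphenyl]-N-methoxy-N-methyl-3,6-dihydro-2H-pyran-2-carboxamide; 15 1-(benzyloxy)-4-(chloromethyl)benzene
Product: 17 1-{(2R,6S)-6-[4-(benzyloxy)-3-methoxyphenyl]-3,6-dihydro-2H-pyran-2-yl}-2-[4-(benzyloxy)phenyl]ethan-1-one, via benzylic Grignard reagent 16 (not isolated)
Conditions: 15, Mg, THF (0.25 M), 0 °C → rt; then 14, THF, −20 → 0 °C; sat. aq. NH4Cl
Reagents that add atoms: none
Why: Weinreb ketone synthesis, in which the Grignard reagent 16 adds only once because the magnesium-chelated tetrahedral adduct survives until the mild NH4Cl quench, which also keeps the α-alkoxy centre from enolising.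

Step 8
Reactants: 17 1-{(2R,6S)-6-[4-(benzyloxy)-3-methoxyphenyl]-3,6-dihydro-2H-pyran-2-yl}-2-[4-(benzyloxy)phenyl]ethan-1-one
Product: 18 (1S)-1-{(2R,6S)-6-[4-(benzyloxy)-3-methoxyphenyl]-3,6-dihydro-2H-pyran-2-yl}-2-[4-(benzyloxy)phenyl]ethan-1-ol
Conditions: Zn(BH4)2, Et2O, −30 → 0 °C; sat. aq. NH4Cl
Reagents that add atoms: none
Why: Chelation-controlled (Cram chelate) reduction, in which zinc bridges the ketone oxygen and ring O1 and hydride enters from the side of the C6 hydrogen (target numbering), away from C5, which should give the 7S carbinol anti to the ring C–O bond.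

Step 9
Reactants: 18 (1S)-1-{(2R,6S)-6-[4-(benzyloxy)-3-methoxyphenyl]-3,6-dihydro-2H-pyran-2-yl}-2-[4-(benzyloxy)phenyl]ethan-1-ol
Product: 19 (2S,6R)-2-[4-(benzyloxy)-3-methoxyphenyl]-6-{(1S)-2-[4-(benzyloxy)phenyl]-1-hydroxyethyl}oxan-4-one
Conditions: PdCl2 (15 mol%), CuCl, O2 (1 atm), DMF/H2O (7:1), rt
Reagents that add atoms: water, O
Why: Tsuji–Wacker oxidation by divalent palladium, in which water adds to the metal-bound alkene at the carbon remote from the electron-withdrawing allylic ring oxygen so that the carbonyl appears at C4, while the free carbinol should not intercept the alkene because a bridged oxypalladation would need both ring substituents axial.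

Step 10
Reactants: 19 (2S,6R)-2-[4-(benzyloxy)-3-methoxyphenyl]-6-{(1S)-2-[4-(benzyloxy)phenyl]-1-hydroxyethyl}oxan-4-one
Product: 20 (2S,6R)-2-(4-hydroxy-3-methoxyphenyl)-6-[(1S)-1-hydroxy-2-(4-hydroxyphenyl)ethyl]oxan-4-one
Conditions: H2 (1 atm), 10% Pd/C, EtOAc, rt
Reagents that add atoms: none
Why: Catalytic hydrogenolysis, in which the two aryl benzyl ethers are cleaved much faster than the cyclic benzylic C2–O1 bond or the ketone is reduced in a neutral solvent, and no stereocentre is affected.

**Compound list**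

1 | 4-(benzyloxy)-3-methoxybenzaldehyde (O-benzylvanillin) | COc1cc(C=O)ccc1OCc1ccccc1 | starting material
2 | 3-(methoxymethoxy)prop-1-ene | C=CCOCOC | starting material
3 | [(Z)-3-(methoxymethoxy)prop-2-en-1-yl]diisopinocampheylborane (isopinocampheyl groups of the (+)-α-pinene series) | COCO/C=C\CB([C@@H]1C[C@@H]2C[C@@H](C2(C)C)[C@H]1C)[C@@H]1C[C@@H]2C[C@@H](C2(C)C)[C@H]1C | intermediate (not isolated)
4 | diisopinocampheylborinate of alcohol 5 (boron on the benzylic oxygen) | COCO[C@H](C=C)[C@H](OB([C@@H]1C[C@@H]2C[C@@H](C2(C)C)[C@H]1C)[C@@H]1C[C@@H]2C[C@@H](C2(C)C)[C@H]1C)c1ccc(OCc2ccccc2)c(OC)c1 | intermediate (not isolated)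
5 | (1R,2R)-1-[4-(benzyloxy)-3-methoxyphenyl]-2-(methoxymethoxy)but-3-en-1-ol | COCO[C@H](C=C)[C@H](O)c1ccc(OCc2ccccc2)c(OC)c1 | intermediate
6 | bromoacetic acid | OC(=O)CBr | starting material
7 | 2-{[(1R,2R)-1-[4-(benzyloxy)-3-methoxyphenyl]-2-(methoxymethoxy)but-3-en-1-yl]oxy}acetic acid | COCO[C@H](C=C)[C@H](OCC(=O)O)c1ccc(OCc2ccccc2)c(OC)c1 | intermediate
8 | N-(alkoxymethyl)-2,2'-bipyridinium triflate derived from 7 (methoxy of the acetal replaced by bipyridinium, acid as trimethylsilyl ester) | c1ccnc(c1)-c1cccc[n+]1CO[C@H](C=C)[C@H](OCC(=O)O[Si](C)(C)C)c1ccc(OCc2ccccc2)c(OC)c1.[O-]S(=O)(=O)C(F)(F)F | intermediate (not isolated)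
9 | 2-{[(1R,2R)-1-[4-(benzyloxy)-3-methoxyphenyl]-2-hydroxybut-3-en-1-yl]oxy}acetic acid | O[C@H](C=C)[C@H](OCC(=O)O)c1ccc(OCc2ccccc2)c(OC)c1 | intermediate
10 | (5R,6R)-5-[4-(benzyloxy)-3-methoxyphenyl]-6-ethenyl-1,4-dioxan-2-one (trans) | O=C1CO[C@H](c2ccc(OCc3ccccc3)c(OC)c2)[C@@H](C=C)O1 | intermediate
11 | trimethylsilyl ketene acetal of 10 (C2–OSiMe3, C2=C3; C5 and C6 as in 10) | C[Si](C)(C)OC1=CO[C@H](c2ccc(OCc3ccccc3)c(OC)c2)[C@@H](C=C)O1 | intermediate (not isolated)
12 | trimethylsilyl (2R,6S)-6-[4-(benzyloxy)-3-methoxyphenyl]-3,6-dihydro-2H-pyran-2-carboxylate | COc1cc([C@@H]2C=CC[C@H](C(=O)O[Si](C)(C)C)O2)ccc1OCc1ccccc1 | intermediate (not isolated)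
13 | (2R,6S)-6-[4-(benzyloxy)-3-methoxyphenyl]-3,6-dihydro-2H-pyran-2-carboxylic acid (cis) | COc1cc([C@@H]2C=CC[C@H](C(=O)O)O2)ccc1OCc1ccccc1 | intermediate
14 | (2R,6S)-6-[4-(benzyloxy)-3-methoxyphenyl]-N-methoxy-N-methyl-3,6-dihydro-2H-pyran-2-carboxamide | COc1cc([C@@H]2C=CC[C@H](C(=O)N(C)OC)O2)ccc1OCc1ccccc1 | intermediate
15 | 1-(benzyloxy)-4-(chloromethyl)benzene | ClCc1ccc(OCc2ccccc2)cc1 | starting material
16 | [4-(benzyloxy)benzyl]magnesium chloride | Cl[Mg]Cc1ccc(OCc2ccccc2)cc1 | intermediate (not isolated)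
17 | 1-{(2R,6S)-6-[4-(benzyloxy)-3-methoxyphenyl]-3,6-dihydro-2H-pyran-2-yl}-2-[4-(benzyloxy)phenyl]ethan-1-one | COc1cc([C@@H]2C=CC[C@H](C(=O)Cc3ccc(OCc4ccccc4)cc3)O2)ccc1OCc1ccccc1 | intermediate
18 | (1S)-1-{(2R,6S)-6-[4-(benzyloxy)-3-methoxyphenyl]-3,6-dihydro-2H-pyran-2-yl}-2-[4-(benzyloxy)phenyl]ethan-1-ol | COc1cc([C@@H]2C=CC[C@H]([C@@H](O)Cc3ccc(OCc4ccccc4)cc3)O2)ccc1OCc1ccccc1 | intermediate
19 | (2S,6R)-2-[4-(benzyloxy)-3-methoxyphenyl]-6-{(1S)-2-[4-(benzyloxy)phenyl]-1-hydroxyethyl}oxan-4-one | COc1cc([C@@H]2CC(=O)C[C@H]([C@@H](O)Cc3ccc(OCc4ccccc4)cc3)O2)ccc1OCc1ccccc1 | intermediate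
20 | (2S,6R)-2-(4-hydroxy-3-methoxyphenyl)-6-[(1S)-1-hydroxy-2-(4-hydroxyphenyl)ethyl]oxan-4-one | COc1cc([C@@H]2CC(=O)C[C@H]([C@@H](O)Cc3ccc(O)cc3)O2)ccc1O | target

**Count and risks**

Total step count: 10. Longest linear sequence: 10 steps (1 to 20; the Grignard reagent 16 is made and used in step 7).

Steps most likely to fail:

1. Step 5 (rearrangement). The lithium enolate of 10 may open to a ketene alkoxide before it is silylated, or the silyl ketene acetal may decompose before the diaxial boat is reached. The fallback sets out from 10 and gives up the amide base and the silyl trap altogether. Soft enolisation with Bu2BOTf and iPr2NEt in CH2Cl2 at −78 °C would give the dibutylboron ketene acetal F1, which is not prone to the ketene-forming elimination. On warming, the same shift would lead to the dibutylboryl ester F2, and hydrolytic work-up at pH 7 would return the acid 13, where the route continues.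

2. Step 9 (oxidation at C4). Hydroxypalladation may occur at the wrong alkene carbon, a palladium hydride may move the double bond into conjugation with the ring oxygen, or the allylic benzylic C2–O1 bond may ionise at the Lewis-acidic metal. The fallback sets out from 18 and replaces the palladium oxidation by hydration and alcohol oxidation. NaH and BnBr (Bu4NI, THF) would give the tribenzyl ether F3. Hg(OAc)2 in THF/H2O would add hydroxyl at C4 and mercury at C3, the carbon next to the allylic oxygen, to give the organomercurial F4 (not isolated). NaBH4/NaOH would then give the C4 alcohol F5, whose C4 configuration is of no consequence. Dess–Martin periodinane would give the ketone F6, and hydrogenolysis of all three benzyl ethers (H2, Pd(OH)2/C, EtOAc) would reach the target 20 directly.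

3. Step 3 (acetal cleavage). The 4-alkoxybenzylic ether may ionise with loss of the glycolate arm, or the acetal may be cleaved incompletely. The fallback sets out from aldehyde 1 and changes the allylic protecting group to one removed by fluoride. Allyl alcohol, SEMCl and iPr2NEt would give allyl SEM ether F7. Metalation and borylation as in step 1 would give the allylborane F8. Addition to 1 would give the borinate F9 and, after oxidation, the SEM-protected syn alcohol F10. Etherification as in step 2 would give the acid F11. TBAF in DMPU at 80 °C would then remove the SEM group by fluoride-triggered fragmentation, with no Lewis or Brønsted acid, and return the hydroxy acid 9.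

**Further compounds**

F1 | step 5 | dibutylboron ketene acetal of 10 | CCCCB(CCCC)OC1=CO[C@H](c2ccc(OCc3ccccc3)c(OC)c2)[C@@H](C=C)O1
F2 | step 5 | dibutylboryl ester of acid 13 | COc1cc([C@@H]2C=CC[C@H](C(=O)OB(CCCC)CCCC)O2)ccc1OCc1ccccc1
F3 | step 9 | benzyl ether of 18 at the C7 oxygen | COc1cc([C@@H]2C=CC[C@H]([C@@H](OCc3ccccc3)Cc3ccc(OCc4ccccc4)cc3)O2)ccc1OCc1ccccc1
F4 | step 9 | C3-acetoxymercurio C4-hydroxy oxane from F3 (C3 and C4 configuration not fixed) | COc1cc([C@@H]2C([Hg]OC(C)=O)C(O)C[C@H]([C@@H](OCc3ccccc3)Cc3ccc(OCc4ccccc4)cc3)O2)ccc1OCc1ccccc1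
F5 | step 9 | C4 alcohol, tribenzyl ether (C4 epimers) | COc1cc([C@@H]2CC(O)C[C@H]([C@@H](OCc3ccccc3)Cc3ccc(OCc4ccccc4)cc3)O2)ccc1OCc1ccccc1
F6 | step 9 | C4 ketone, tribenzyl ether of the target | COc1cc([C@@H]2CC(=O)C[C@H]([C@@H](OCc3ccccc3)Cc3ccc(OCc4ccccc4)cc3)O2)ccc1OCc1ccccc1
F7 | step 3 | 3-{[2-(trimethylsilyl)ethoxy]methoxy}prop-1-ene (allyl SEM ether) | C=CCOCOCC[Si](C)(C)C
F8 | step 3 | [(Z)-3-{[2-(trimethylsilyl)ethoxy]methoxy}prop-2-en-1-yl]diisopinocampheylborane | C[Si](C)(C)CCOCO/C=C\CB([C@@H]1C[C@@H]2C[C@@H](C2(C)C)[C@H]1C)[C@@H]1C[C@@H]2C[C@@H](C2(C)C)[C@H]1C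
F9 | step 3 | diisopinocampheylborinate of alcohol F10 | C[Si](C)(C)CCOCO[C@H](C=C)[C@H](OB([C@@H]1C[C@@H]2C[C@@H](C2(C)C)[C@H]1C)[C@@H]1C[C@@H]2C[C@@H](C2(C)C)[C@H]1C)c1ccc(OCc2ccccc2)c(OC)c1
F10 | step 3 | (1R,2R)-1-[4-(benzyloxy)-3-methoxyphenyl]-2-{[2-(trimethylsilyl)ethoxy]methoxy}but-3-en-1-ol | C[Si](C)(C)CCOCO[C@H](C=C)[C@H](O)c1ccc(OCc2ccccc2)c(OC)c1
F11 | step 3 | 2-{[(1R,2R)-1-[4-(benzyloxy)-3-methoxyphenyl]-2-{[2-(trimethylsilyl)ethoxy]methoxy}but-3-en-1-yl]oxy}acetic acid | C[Si](C)(C)CCOCO[C@H](C=C)[C@H](OCC(=O)O)c1ccc(OCc2ccccc2)c(OC)c1
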